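Remark (assumption on numbering): the target is treated as a 4,5‑seco‑guaiane (xanthane‑type) 12,6‑olide and all intermediates carry its numbering. Ring carbons are C‑1, C‑5, C‑6, C‑7, C‑8, C‑9, C‑10; the side chain is C‑2(=O), C‑3=C‑4, C‑15; the lactone is C‑11, C‑12(=O), C‑13(=CH2); the methyl is C‑14. α is the face of O‑6; β is the opposite face.

## Analysis of the target

The target is a cycloheptane (C‑1, C‑5 to C‑10) cis‑fused at C‑6/C‑7 to an α‑methylene‑γ‑butyrolactone. C‑1 carries a hydroxyl and an (E)‑but‑2‑enoyl chain, C‑5 a (Z)‑2‑methylbut‑2‑enoate (angelate), C‑9 a hydroxyl and C‑10 a methyl. Six of the seven ring carbons are stereocentres, (1S,5S,6R,7S,9R,10S). O‑6, C‑11 (on C‑7), C‑14 and HO‑1 lie on the α face; O‑5, HO‑9 and the C‑1 acyl group lie on the β face. The relations are therefore: lactone cis, O‑5/O‑6 trans, HO‑1/O‑5 trans, HO‑9/CH3‑10 trans, and CH3‑10 cis to HO‑1 and to the C‑7 side chain. The sensitive groups are the α‑methylene lactone (Michael acceptor), the tertiary α‑ketol next to an acyloxy carbon (ketol shift, acyl migration, retro‑aldol), the angelate (Z to E isomerisation) and the enone. The hard points are the quaternary carbinol C‑1 between two stereocentres, the all‑trans O‑1/O‑5/O‑6 array on a flexible ring, and the C‑10 methyl. In any cyclohexanone precursor that methyl corresponds to the less stable, axial epimer.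

## Retrosynthetic reasoning

Angelate and silyl ether. The angelate is put on last but one, because it isomerises easily. Target 23 comes from silyl ether 22, and 22 from the 1,5‑diol 21 by acylation of the only free secondary hydroxyl.

C‑5 carbinol. The trans HO‑1/O‑5 relation is that of a hydroxyl‑directed reduction. Diol 21 goes back to ketone 20, in which the C‑1 hydroxyl delivers hydride to the α face of C‑5.

Key disconnection, C‑1–C‑10. In 20 the unit O=C‑5–C‑1(OH)–C‑2=O is a 2‑hydroxy‑1,3‑dicarbonyl. Such a unit is the product of an α‑ketol shift of a β‑hydroxy‑α‑dione. Cutting C‑1–C‑10 and re‑attaching C‑10 to C‑5 contracts the ring to the cyclohexanol 19, which carries the whole C‑1–C‑4/C‑15 chain as an exocyclic ene‑dione. Forward, one 1,2‑shift makes the seven‑membered ring and the quaternary carbinol, and transfers the C‑5 configuration of 19 to C‑1. It is cut here because no other bond removes the medium ring and the hardest stereocentre together.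

C‑5–C‑1 bond. Dione 19 comes from diazo ketone 18 by oxygen transfer. 18 comes from the bicyclic keto lactone 13 and diazo enone 16 by an aldol‑type addition; the nucleophile must enter 13 from the β face. 16 comes from enone 14.

Lactone C‑6–O bond. Lactone 13 goes back to keto acid 11. Forward, the carboxylate displaces a C‑6 leaving group, which can only give the cis ring fusion.

Oxidation levels. Acid and ketone of 11 come from diol 9 through keto enal 10. Diol 9 comes from 8 and 8 from oxirane 7; the oxirane is the masked form of the allylic alcohol.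

C‑9/C‑10. The trans HO‑9/CH3‑10 pair is the signature of a syn hydration of a trisubstituted alkene. Silyl ether 7 and alcohol 6 go back to alkene 4. The oxirane in 4 protects the second alkene from borane.

Chiral pool. Compounds 4, 3 and 2 lead to (R)‑carvone 1. Its stereocentre is C‑7, its isopropenyl group becomes C‑11/C‑12/C‑13, its methyl is C‑14 and its carbonyl carbon is C‑5.

## Alternatives that were turned down

Alternative 1: the textbook route cuts C‑5=C‑6 and closes the ring by ring‑closing metathesis of the acyclic polyene A1 to cycloheptene A2, followed by epoxidation and lactonisation. It was turned down for three reasons. A1 needs C‑1, C‑7, C‑9 and C‑10 set one by one on an open chain. The metathesis has to choose among four alkenes, one of them on a fully substituted carbinol carbon. And A2 still needs face‑selective oxidation of a flexible ring. The route is longer and none of its steps uses the α‑ketol.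

Alternative 2: a [4+3] cycloaddition of an oxyallyl cation to a 3‑substituted furan would form C‑5–C‑6 and C‑9–C‑10 and give the oxabicycle A3. Its rigid frame would control C‑10, C‑5 and C‑1 well. It was turned down because the oxygen bridge makes O‑6 and O‑9 cis while the target has them trans, so a late ether cleavage with inversion at C‑6 is needed. The two unsymmetrical partners also raise a regiochemical problem, and A3 is racemic without an auxiliary or a resolution.

Alternative 3: ring expansion of a silyl enol ether derived from 1 by cyclopropanation and oxidative cyclopropanol opening would give cycloheptenone A4, with the carvone carbonyl as C‑1 and the new carbon as C‑5. It was turned down because the new carbon arrives as a bare CH. C‑1 then has to be set by an intermolecular addition and C‑5/C‑6 by an epoxidation, both on a flexible ring. C‑10 also stays next to a ketone through several Lewis‑acidic and basic steps, where it can relax to the wrong epimer.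

Key step: step 14

## Steps

Step 1
Reactants: 1 (R)‑(–)‑carvone
Product: 2 (5R)‑2‑methyl‑5‑(2‑methyloxiran‑2‑yl)cyclohex‑2‑en‑1‑one (both oxirane epimers)
Conditions: mCPBA, CH2Cl2, 0 °C
Reagents that add atoms: 3‑chloroperoxybenzoic acid, OOC(=O)c1cccc(Cl)c1
Why: Peracid epoxidation takes the electron‑rich 1,1‑disubstituted alkene and leaves the enone alkene; the oxirane masks this alkene against borane and later becomes the C‑12 alcohol, and its own configuration is lost in step 6.

Step 2
Reactants: 2
Product: 3 (1R,5R)‑2‑methyl‑5‑(2‑methyloxiran‑2‑yl)cyclohex‑2‑en‑1‑ol (5α‑OH, cis to the C‑7 side chain)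
Conditions: NaBH4, CeCl3·7H2O, MeOH, –78 °C
Reagents that add atoms: none
Why: Luche 1,2‑reduction; hydride should add anti to the C‑7 substituent and give the cis alcohol, as carvone itself does.

Step 3
Reactants: 3
Product: 4 triethylsilyl ether of 3 (5α‑OSiEt3)
Conditions: Et3SiCl, imidazole, CH2Cl2, 0 °C
Reagents that add atoms: chlorotriethylsilane, CC[Si](Cl)(CC)CC
Why: Silylation under non‑basic conditions avoids attack of a C‑5 alkoxide on the cis oxirane; the silyl ether is bulky enough to steer step 4 and can be removed beside a TBS ether.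

Step 4
Reactants: 4
Product: 6 cyclohexanol with 5α‑OSiEt3, 7α‑(2‑methyloxiran‑2‑yl), 9β‑OH, 10α‑CH3, via C‑9 alkylborane 5 (not isolated)
Conditions: BH3·THF, THF, 0 °C to rt; then NaOH, H2O2, 0 °C
Reagents that add atoms: hydrogen peroxide, OO
Why: Hydroboration–oxidation puts boron on the less substituted C‑9, and the syn addition makes HO‑9 and CH3‑10 trans by necessity. Attack should come from the β face, because the allylic silyloxy group sits below the alkene plane on the α side next to C‑10; the oxirane should survive borane at this temperature.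

Step 5
Reactants: 6
Product: 7 the 9β‑tert‑butyldimethylsilyl ether of 6
Conditions: TBSCl, imidazole, DMAP (cat.), DMF, 40 °C
Reagents that add atoms: tert‑butylchlorodimethylsilane, CC(C)(C)[Si](C)(C)Cl
Why: Standard silylation; a chloride is used instead of a triflate so that the oxirane is not opened.

Step 6
Reactants: 7
Product: 8 allylic alcohol: cyclohexane with 5α‑OSiEt3, 7α‑(3‑hydroxyprop‑1‑en‑2‑yl), 9β‑OTBS, 10α‑CH3
Conditions: Et2Al(2,2,6,6‑tetramethylpiperidide) (from n‑BuLi, tetramethylpiperidine, Et2AlCl), toluene, 0 °C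
Reagents that add atoms: none
Why: Aluminium‑amide isomerisation of an epoxide to an allylic alcohol by syn β‑elimination; the proton is taken from the unhindered methyl, so both oxirane epimers converge on the 2‑substituted allyl alcohol.

Step 7
Reactants: 8
Product: 9 diol: cyclohexane with 5α‑OH, 7α‑(3‑hydroxyprop‑1‑en‑2‑yl), 9β‑OTBS, 10α‑CH3
Conditions: PPTS (cat.), MeOH, 0 °C to rt
Reagents that add atoms: none
Why: Acid‑catalysed methanolysis cleaves the triethylsilyl ether much faster than the hindered secondary TBS ether.

Step 8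
Reactants: 9
Product: 10 keto enal: 7α‑(3‑oxoprop‑1‑en‑2‑yl)‑9β‑OTBS‑10α‑methylcyclohexan‑5‑one
Conditions: Dess–Martin periodinane, NaHCO3, CH2Cl2, 0 °C to rt
Reagents that add atoms: none
Why: One buffered, non‑enolising oxidation raises both hydroxyls; the axial‑type C‑10 methyl next to the new ketone should not epimerise under these conditions.

Step 9
Reactants: 10
Product: 11 keto acid: 2‑[(7α)‑5‑oxo‑9β‑OTBS‑10α‑methylcyclohexyl]acrylic acid
Conditions: NaClO2, NaH2PO4, 2‑methyl‑2‑butene, t‑BuOH/H2O, rt
Reagents that add atoms: sodium chlorite, [Na+].[O-]Cl=O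
Why: Pinnick oxidation converts the enal to the acrylic acid without touching the ketone or the alkene.

Step 10
Reactants: 11
Product: 13 cis‑fused keto lactone (6α‑O, 7α‑C; 9β‑OTBS, 10α‑CH3, C‑5 ketone, α‑methylene lactone), via 6β‑iodo keto acid 12 (not isolated)
Conditions: LDA (2.2 equiv), THF, –78 °C; I2, –78 to 0 °C
Reagents that add atoms: none
Why: Kinetic deprotonation at the C‑6 methylene and iodination give the α‑iodo ketone, which the carboxylate displaces in a 5‑exo‑tet SN2 with inversion. Only the cis ring fusion can form, and the iodide epimers interconvert, so the closure is stereoconvergent; C‑10 is not deprotonated.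

Step 11
Reactants: 14 (E)‑pent‑3‑en‑2‑one
Product: 16 (E)‑1‑diazopent‑3‑en‑2‑one, via trifluoroacetyl diketone 15 (not isolated)
Conditions: LiHMDS, THF, –78 °C; CF3CO2CH2CF3; aq. HCl; then MsN3, Et3N, H2O, MeCN, rt
Reagents that add atoms: methanesulfonyl azide, CS(=O)(=O)N=[N+]=[N-]
Why: Detrifluoroacetylative diazo transfer; trifluoroacetylation of the kinetic enolate activates the methyl group, and this is the established way to α′‑diazo enones that do not survive direct diazo transfer.

Step 12
Reactants: 13; 16
Product: 18 diazo aldol adduct: lactone 13 with C‑5 now a carbinol (5α‑OH) carrying a β‑oriented 1‑diazo‑2‑oxopent‑3‑enyl group, via lithiated diazoketone 17 (not isolated)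
Conditions: 16, LDA, THF, –78 °C; then 13; AcOH, –78 °C
Reagents that add atoms: none
Why: Aldol‑type addition of an α‑lithio diazo ketone to a ketone. In the preferred chair of 13 the axial C‑7–C‑11 bond and the lactone block the α face, so equatorial attack from the β face should give the 5α‑alcohol.

Step 13
Reactants: 18
Product: 19 β‑hydroxy ene‑1,2‑dione: 5α‑OH, 5β‑[(E)‑1,2‑dioxopent‑3‑enyl]
Conditions: dimethyldioxirane, acetone, –20 to 0 °C
Reagents that add atoms: dimethyldioxirane, CC1(C)OO1
Why: Oxygen transfer from the dioxirane to the diazo carbon with loss of nitrogen gives the vicinal dione; the electron‑poor alkenes react far more slowly at this temperature.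

Step 14
Reactants: 19
Product: 20 ring‑expanded ketol: cyclohepta‑fused lactone with C‑5 ketone, 1α‑OH, 1β‑(E)‑but‑2‑enoyl, 6α‑O, 7α‑C, 9β‑OTBS, 10α‑CH3
Conditions: Sc(OTf)3 (10 mol %), 4 Å MS, CH2Cl2, –20 to 0 °C
Reagents that add atoms: none
Why: Scandium(III) binds O‑5, O‑1 and O‑2 of 19, which holds O‑5–C‑5–C‑1=O‑1 syn‑periplanar and activates C‑1; C‑10 then shifts from C‑5 to C‑1 while the proton passes from O‑5 to O‑1 (α‑ketol rearrangement). The closest known reaction type is the Lewis‑acid α‑ketol ring expansion of 1‑acylcycloalkanols and of β‑hydroxy‑α‑dicarbonyls to α‑hydroxy‑β‑dicarbonyls, as in the D‑homo‑annulation of 17‑hydroxy‑20‑keto steroids. The seven‑membered ring is formed by ring enlargement through a three‑centre transition state (C‑5–C‑10 broken, C‑1–C‑10 made), not by a cyclisation. The new stereocentre C‑1 is set by transfer from C‑5: with the chain on the β face of C‑5 and O‑1 syn to O‑5, C‑10 reaches the face of the C‑1 carbonyl that leaves HO‑1 on α and the acyl group on β. C‑10 migrates with retention, so the methyl configuration is carried over. The step needs C‑10 to migrate and not C‑6; C‑6 bears the electron‑withdrawing lactone oxygen and is the poorer migrating group. The driving force is the loss of the vicinal dicarbonyl, estimated to outweigh the added strain of the cycloheptanone. A further 1,2‑acyl shift in 20 is held back by the low temperature and by taking 20 directly into step 15.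

Step 15
Reactants: 20
Product: 21 1α,5β‑diol (C‑2 enone, lactone and 9β‑OTBS unchanged)
Conditions: Me4NBH(OAc)3, MeCN/AcOH, –30 °C
Reagents that add atoms: none
Why: Hydroxyl‑directed triacetoxyborohydride reduction; the boron bound to HO‑1 delivers hydride to the α face of C‑5 and gives the trans diol. The saturated, acyloxy‑activated C‑5 ketone should react before the conjugated C‑2 ketone.

Step 16
Reactants: 21
Product: 22 5β‑angelate of 21 (9β‑OTBS)
Conditions: angelic acid, 2,4,6‑trichlorobenzoyl chloride, Et3N, toluene, rt; then 21, 75 °C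
Reagents that add atoms: angelic acid, C/C=C(/C)C(=O)O
Why: Yamaguchi esterification through the mixed anhydride, run without a nucleophilic catalyst so that the Z double bond does not isomerise; only the secondary C‑5 hydroxyl is free to react, the tertiary C‑1 hydroxyl is inert.

Step 17
Reactants: 22
Product: 23 target, CNP0149130.1
Conditions: HF·pyridine, pyridine/THF, 0 °C to rt
Reagents that add atoms: none
Why: Buffered fluoride desilylation; basic fluoride is avoided because it could trigger ketol or acyl shifts and angelate isomerisation.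

## Compound list

1 | (R)‑(–)‑carvone | O=C1C[C@H](C(C)=C)CC=C1C | starting material
2 | (5R)‑2‑methyl‑5‑(2‑methyloxiran‑2‑yl)cyclohex‑2‑en‑1‑one, oxirane epimers | O=C1C[C@H](C2(C)CO2)CC=C1C | intermediate
3 | (1R,5R)‑2‑methyl‑5‑(2‑methyloxiran‑2‑yl)cyclohex‑2‑en‑1‑ol | O[C@@H]1C[C@H](C2(C)CO2)CC=C1C | intermediate
4 | triethylsilyl ether of 3 | CC[Si](CC)(CC)O[C@@H]1C[C@H](C2(C)CO2)CC=C1C | intermediate
5 | C‑9 alkylborane (9β‑BH2, 10α‑CH3) | CC[Si](CC)(CC)O[C@@H]1C[C@H](C2(C)CO2)C[C@@H](B)[C@@H]1C | intermediate
6 | 9β‑alcohol (5α‑OSiEt3, 10α‑CH3, oxirane side chain) | CC[Si](CC)(CC)O[C@@H]1C[C@H](C2(C)CO2)C[C@@H](O)[C@@H]1C | intermediate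
7 | 9β‑OTBS, 5α‑OSiEt3 oxirane | CC[Si](CC)(CC)O[C@@H]1C[C@H](C2(C)CO2)C[C@@H](O[Si](C)(C)C(C)(C)C)[C@@H]1C | intermediate
8 | allylic alcohol (C‑12 OH), 5α‑OSiEt3, 9β‑OTBS | CC[Si](CC)(CC)O[C@@H]1C[C@H](C(=C)CO)C[C@@H](O[Si](C)(C)C(C)(C)C)[C@@H]1C | intermediate
9 | 5α,12‑diol, 9β‑OTBS | O[C@@H]1C[C@H](C(=C)CO)C[C@@H](O[Si](C)(C)C(C)(C)C)[C@@H]1C | intermediate
10 | keto enal | O=C1C[C@H](C(=C)C=O)C[C@@H](O[Si](C)(C)C(C)(C)C)[C@@H]1C | intermediate
11 | keto acid | O=C1C[C@H](C(=C)C(=O)O)C[C@@H](O[Si](C)(C)C(C)(C)C)[C@@H]1C | intermediate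
12 | 6β‑iodo keto acid | O=C1[C@@H](I)[C@H](C(=C)C(=O)O)C[C@@H](O[Si](C)(C)C(C)(C)C)[C@@H]1C | intermediate
13 | cis‑fused keto lactone | C=C1C(=O)O[C@@H]2[C@H]1C[C@@H](O[Si](C)(C)C(C)(C)C)[C@H](C)C2=O | intermediate
14 | (E)‑pent‑3‑en‑2‑one | C/C=C/C(C)=O | starting material
15 | (E)‑1,1,1‑trifluorohept‑5‑ene‑2,4‑dione | C/C=C/C(=O)CC(=O)C(F)(F)F | intermediate
16 | (E)‑1‑diazopent‑3‑en‑2‑one | C/C=C/C(=O)C=[N+]=[N-] | intermediate
17 | (E)‑1‑diazo‑1‑lithiopent‑3‑en‑2‑one | C/C=C/C(=O)C([Li])=[N+]=[N-] | intermediate
18 | diazo aldol adduct (5α‑OH) | C=C1C(=O)O[C@@H]2[C@H]1C[C@@H](O[Si](C)(C)C(C)(C)C)[C@H](C)[C@@]2(O)C(=[N+]=[N-])C(=O)/C=C/C | intermediate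
19 | β‑hydroxy ene‑1,2‑dione | C=C1C(=O)O[C@@H]2[C@H]1C[C@@H](O[Si](C)(C)C(C)(C)C)[C@H](C)[C@@]2(O)C(=O)C(=O)/C=C/C | intermediate
20 | ring‑expanded ketol (C‑5 ketone, 1α‑OH) | C=C1C(=O)O[C@@H]2[C@H]1C[C@@H](O[Si](C)(C)C(C)(C)C)[C@H](C)[C@@](O)(C(=O)/C=C/C)C2=O | intermediate
21 | 1α,5β‑diol | C=C1C(=O)O[C@@H]2[C@H]1C[C@@H](O[Si](C)(C)C(C)(C)C)[C@H](C)[C@@](O)(C(=O)/C=C/C)[C@H]2O | intermediate
22 | 5β‑angelate, 9β‑OTBS | C=C1C(=O)O[C@@H]2[C@H]1C[C@@H](O[Si](C)(C)C(C)(C)C)[C@H](C)[C@@](O)(C(=O)/C=C/C)[C@H]2OC(=O)/C(C)=C\C | intermediate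
23 | (3aS,5R,6S,7S,8S,8aR)‑7‑[(E)‑but‑2‑enoyl]‑5,7‑dihydroxy‑6‑methyl‑3‑methylidene‑2‑oxo‑octahydrocyclohepta[b]furan‑8‑yl (Z)‑2‑methylbut‑2‑enoate | C=C1C(=O)O[C@@H]2[C@H]1C[C@@H](O)[C@H](C)[C@@](O)(C(=O)/C=C/C)[C@H]2OC(=O)/C(C)=C\C | target

## Step count and risks

Total: 17 steps. Longest linear sequence: 16 steps (steps 1 to 10 and 12 to 17 from 1); step 11 is the side branch.

Step 14 (key step). The ketol shift may stall at an equilibrium, because the balance between dione relief and cycloheptanone strain is only estimated. The product may also go on by a 1,2‑acyl shift between C‑1 and C‑5, or some C‑6 migration may compete. Fallback: from 18 the shift is made irreversible at the diazo stage. Rh2(OAc)4 in CH2Cl2 should give, by the known carbenoid 1,2‑alkyl shift, the ring‑expanded 1‑acyl‑cycloheptan‑5‑one F1. Hydroxylation of F1 at C‑1 with an oxaziridine would return to 20. In this fallback the C‑1 configuration is no longer transferred from C‑5. The C‑10 methyl is expected to bias the enol toward the wrong face, so a chiral (camphorsulfonyl)oxaziridine would have to override that bias.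

Step 12. The lithiated diazo ketone may add in a conjugate sense to the α‑methylene lactone, or act as a base on the α‑acyloxy ketone. Fallback: from 13 the methylene group is masked as its dimethylamine adduct F2 (Me2NH, THF). The aldol addition of 17 to F2 would give the amino diazo adduct F3. Excess dimethyldioxirane would then oxidise the diazo group and the amine; Cope elimination of the N‑oxide restores the methylene group and returns to 19.

Step 4. The facial selectivity of the hydroboration rests on a pseudo‑equatorial silyloxy group and may be only moderate; slow reduction of the oxirane by borane is a second risk. Fallback: from 4 the hydroboration is run under reagent control with monoisopinocampheylborane of the matching sense, followed by the same oxidation to 6. This makes no new isolable compound (F0).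

Step 10. Enolisation may not be fully regioselective, the C‑10 centre may epimerise, or HI may be eliminated from 12. Fallback: from 11 the C‑6 oxygen is introduced first. Rubottom oxidation of the kinetic silyl enol ether (LDA, Me3SiCl; mCPBA) should give the 6β‑hydroxy keto acid F4, trans to the side chain. Mitsunobu lactonisation of F4 with inversion at C‑6 returns to 13.

Step 15. Hydride may also reduce the C‑2 enone carbonyl, which is α to the same hydroxyl. Fallback: from 20 both carbonyls are reduced on purpose with excess Me4NBH(OAc)3 at rt to the triol F5. MnO2 then re‑oxidises only the allylic C‑2 alcohol and returns to 21.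

## Further compounds

F1 | step 14 | ring‑expanded β‑diketone, 1‑[(E)‑but‑2‑enoyl]cycloheptan‑5‑one fused to the lactone (C‑1 enolisable) | C=C1C(=O)O[C@@H]2[C@H]1C[C@@H](O[Si](C)(C)C(C)(C)C)[C@H](C)C(C(=O)/C=C/C)C2=O
F2 | step 12 | dimethylamine adduct of 13 (C‑11 epimers) | CN(C)CC1C(=O)O[C@@H]2[C@H]1C[C@@H](O[Si](C)(C)C(C)(C)C)[C@H](C)C2=O
F3 | step 12 | diazo aldol adduct of F2 | CN(C)CC1C(=O)O[C@@H]2[C@H]1C[C@@H](O[Si](C)(C)C(C)(C)C)[C@H](C)[C@@]2(O)C(=[N+]=[N-])C(=O)/C=C/C
F0 | step 4 | none | none
F4 | step 10 | 6β‑hydroxy keto acid | O=C1[C@@H](O)[C@H](C(=C)C(=O)O)C[C@@H](O[Si](C)(C)C(C)(C)C)[C@@H]1C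
F5 | step 15 | 1α,2,5β‑triol (C‑2 epimers) | C=C1C(=O)O[C@@H]2[C@H]1C[C@@H](O[Si](C)(C)C(C)(C)C)[C@H](C)[C@@](O)(C(O)/C=C/C)[C@H]2O
A1 | alternative 1 | acyclic metathesis precursor with vinyl groups at C‑1 and C‑7 | C=C[C@](O[Si](CC)(CC)CC)(C(=O)/C=C/C)[C@@H](C)[C@H](O[Si](C)(C)C(C)(C)C)C[C@H](C=C)C(=C)C(=O)OC
A2 | alternative 1 | cycloheptene with C‑5=C‑6 from ring‑closing metathesis | C=C(C(=O)OC)[C@@H]1C[C@@H](O[Si](C)(C)C(C)(C)C)[C@H](C)[C@@](O[Si](CC)(CC)CC)(C(=O)/C=C/C)C=C1
A3 | alternative 2 | 8‑oxabicyclo[3.2.1]oct‑6‑en‑3‑one with equatorial C‑10 methyl and an acetate side chain on C‑7 (racemic, relative configuration) | COC(=O)CC1=C[C@H]2O[C@@H]1CC(=O)[C@H]2C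
A4 | alternative 3 | cyclohept‑2‑enone from ring expansion of a carvone‑derived silyl enol ether | O=C1C=C[C@H](C(C)=C)C[C@@H](O[Si](C)(C)C(C)(C)C)[C@@H]1C
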